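All runs were generated by integration for an exercise, and the scatter is random.

How much target stands after 20 min when the initiator goes from 5.0 mM to 40 mM, and does that row fall all the way?

all flasks: starting material 0.039 M; coupling partner 0.0429 M; transfer agent 1.95 mM
- Wednesday's: initiator 4.7 mM; run made earlier
- Sunday's: initiator 13 mM; run made earlier
- Thursday's: initiator 44 mM; run made earlier
- west: initiator 5.0 mM; time 20 min
- south-east: initiator 10 mM; time 20 min
- north-west: initiator 20 mM; time 20 min
- north-east: initiator 40 mM; time 20 min

- Wednesday's (time / min: target / %, starting material / %): 0.833: 9.7, 84.9; 2.50: 39.8, 46.1; 5.00: 53.4, 27.9; 8.00: 59.4, 17.9; 10.0: 60.1, 16.4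
- Sunday's (time / min: target / %, starting material / %): 0.833: 31.7, 52.6; 1.50: 44.9, 28.9; 3.00: 58.3, 0.4; 5.00: 58.0, 0; 10.0: 58.1, 0.2
- Thursday's (time / min: target / %, starting material / %): 2.00: 48.1, 0; 4.00: 47.8, 0; 6.00: 48.1, 0; 8.00: 48.0, 0.5; 10.0: 48.4, 0

(scatter of a reading: 0.5 percentage points)

- percent here means starting material units held: one ended chains counts as two
- what is said of target includes idle adduct
- what was read earlier has a scatter of 0.5 percentage points, one standard deviation
- reactions considered so far: coupling partner + target <-> idle adduct; 2 idle radical -> ended radicals; starting material + second chain carrier -> by-product + first chain carrier; 2 first chain carrier -> ended chains; starting material + initiating radical -> capped initiator + first chain carrier; initiator -> 2 initiating radical; coupling partner + first chain carrier -> target + second chain carrier; transfer agent + first chain carrier -> side product + idle radical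
- "hardly changes" means that all values lie within two and a half points (for a concentration: within two and a half percent of the largest)

* amount of target at the end, in percent of the starting material charged for west, south-east, north-west, north-east, in this order
* the shape of the row from first to last (hardly changes / rises all the way / rises, then falls / falls all the way / falls, then rises)

You can work on this with two amounts: the initiating radicals charged, two per initiator, and the loss, meaning the starting material used up without standing as target. In Wednesday's run at 10.0 min the loss is 9.17 mM against 9.40 mM of radicals charged, which gives 0.975 for the price, the starting material lost per radical charged. In Thursday's run, where starting material reads 0% at 2.00 min, the price at 10.0 min reads 0.229, so I take it that a radical pays the full price while it still has starting material to meet. My own reckoning for west is therefore that target plus unused starting material should come to 75.0% of the charge.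

The forecast, holding that “each radical started ends in termination and takes starting material with it”, gives 63%, 60.5%, 55% and 49%, a row that falls all the way. Set beside my sum, its south-east value leaves 15 percentage points for unused starting material in west if west is to stay on top, and Wednesday's run, with less initiator than west and at half the time asked, still read 16.4% at 10.0 min, more than that margin, so the first step of the row is the one I would watch.

The flasks give 64.5%, 60.4%, 54.0% and 48.3%, a row that falls all the way.

    coupling partner + target ⇌ idle adduct, settled at all times (K = 500 M⁻¹)
    2 idle radical → ended radicals (k = 1.10 × 10⁷ M⁻¹ s⁻¹)
    starting material + second chain carrier → by-product + first chain carrier (k = 1600 M⁻¹ s⁻¹)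
    2 first chain carrier → ended chains (k = 2.00 × 10⁶ M⁻¹ s⁻¹)
    starting material + initiating radical → capped initiator + first chain carrier (k = 38000 M⁻¹ s⁻¹)
    initiator → 2 initiating radical (k = 0.00560 s⁻¹)
    coupling partner + first chain carrier → target + second chain carrier (k = 1900 M⁻¹ s⁻¹)
    transfer agent + first chain carrier → side product + idle radical (kL = 1.20 × 10⁵ M⁻¹ s⁻¹)

West holds 9.9% of unused starting material and 74.4% together with target, against the 75.0% reckoned from the price of 0.975. In south-east, with 0% unused, the loss set against the radicals charged less the 0.00444 M of initiating radical still standing gives a price of 0.993. In west at 1.78 min, the rate at which second chain carrier uses starting material stands at 3.2 times the rate at which initiating radical uses it, up from 0.35 just after the start, and west ends with 0.0252 M of by-product against 0.00999 M of capped initiator.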